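**Remark on the chemistry (assumption):** the target has no stereocentre and no hindered axis (the C3–O–C7' ether rotates freely), so it is achiral and "single enantiomer" places no demand on the route; only constitution has to be controlled.

Locants: ring system A is the coumarin that carries the free 7-OH and the ether at C3; ring system B (primed locants) is the coumarin bound through O7'.

## The problem

The target is an ether-linked dimer of a single monomer: C3 of ring system A (7-hydroxy-6,8-dimethoxycoumarin) carries the phenolic oxygen O7' of a second 6,8-dimethoxycoumarin B. The one strategic bond, C3–O7', joins two positions of like polarity: O7' is a phenol oxygen, and C3 is the vinylogous para carbon of the C7 phenol of ring A (O7–C7···C4a–C4=C3), also nucleophilic. Polar solutions therefore need either an umpoled C3 (a 3-halocoumarin, prone to attack at C4 and to ring contraction under base) facing a weakly nucleophilic phenoxide flanked by two OMe groups, or a later construction of ring A on an O7'–CH2 unit. Because the two halves are the same compound, every stepwise route spends steps on telling them apart (which phenol stays free, which C3 is substituted). Each benzene ring carries four contiguous oxygens (O1, 8-OMe, 7-O, 6-OMe) beside the ring-fusion carbon, a pattern that must come from a cheap arene. The sensitive groups are two lactones (hydroxide, amines), an aryl vinyl ether, and a free, acidic phenol that is oxidised easily once ionised.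

The feature that makes the key step possible: O7 and C3 are the only two unblocked spin-bearing atoms of the phenoxyl radical of this ring system (C6 and C8 carry OMe, C4a is the ring fusion). The C3–O7' bond is thus the head-to-tail radical-dimer linkage of the monomer. In addition, C3 is the carbon that a Knoevenagel coumarin synthesis delivers with a carboxyl group, which can leave as CO2 when the coupled ring A re-aromatises.

## Retrosynthesis

**9 ⇒ 8.** The C3'–H bond of ring B is traced back to a C3'–CO2H bond (protodecarboxylation). Adding this carboxyl makes the two halves of 8 derive from one and the same monomer and gives the coupling carbon of ring A a leaving group other than a proton. An ester or nitrile at C3' would need an extra hydrolysis. The forward step must remove CO2 from an alkenoic acid without touching the aryl vinyl ether, the lactones or the phenol.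

**8 ⇒ 6 + 6.** The C3–O7' ether bond is cut, and a carboxyl group is restored at C3 of ring A, so that both fragments are the same acid 6. Against the neighbouring polar cut (3-halocoumarin plus phenoxide) this needs no differentiation of the halves and no protecting group. Against a cut inside ring A, it makes both ring systems by one ring synthesis. The precursor has half the carbon skeleton (C12 against C23). The forward reaction is an anodic dehydrodimerisation through the quinone methide ether 7, which loses CO2 to give 8. It must favour O7'–C3 over C3–C3' coupling and must stop at the dimer. The parent phenol without the carboxyl group is discussed under Alternative 3.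

**6 ⇒ 3 + 4.** The pyranone is cut at C3=C4 and O1–C2: Knoevenagel condensation of salicylaldehyde 3 with Meldrum's acid 4 through arylidene 5, then lactonisation by the 2-OH with loss of acetone. This is the mildest coumarin synthesis and delivers the C3 carboxyl without an extra step. A Pechmann approach would need a 2,4-dimethoxyresorcinol that is not a stock chemical. The forward step only requires that the 2-OH, not the 4-OH, closes the ring, which geometry dictates.

**3 ⇒ 2 ⇒ 1.** The C2–O bond is cut back to C2–Br and then to C2–H. Syringaldehyde 1 already holds the formyl carbon and three of the four oxygens in the right places. Its two free ring positions (C2, C6) are equivalent, so there is no regiochemical question. The forward steps are an electrophilic bromination and a copper-mediated hydroxylation that must not trigger Cannizzaro chemistry.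

## Roads not taken

**Alternative 1:** (the most obvious) Cut ring A at C3=C4 and O1–C2, keeping an O7'–CH2 unit. Forward key step: Perkin-type condensation of aldehyde 3 with 2-[(6,8-dimethoxy-2-oxo-2H-chromen-7-yl)oxy]acetic acid A2 in hot Ac2O/base, then de-O-acetylation at O7. A2 would come from 7-hydroxy-6,8-dimethoxy-2H-chromen-2-one (isofraxidin) A1 (3 plus Ph3P=CHCO2Et at about 200 °C) by O-alkylation with a bromoacetate and ester cleavage. This is reliable, but it builds the two identical halves by two different ring syntheses in sequence and needs five operations after 3 where the chosen plan needs three. The C3–O bond is made at the sp3 level and raised to the enol ether only in a forcing condensation, where acetic anhydride competes as the CH-acid partner. It is kept as the fallback for step 4.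

**Alternative 2:** Cut C3–O7' in the polar sense. Forward key step: Ullmann-type C–O coupling of the phenoxide of A1 with 3-bromo-6,8-dimethoxy-7-(methoxymethoxy)-2H-chromen-2-one A3 (from A1 by C3 bromination and O-protection) to give the MOM ether A4, then acid. The nucleophile is an acidic, electron-poor phenoxide with two ortho OMe groups, a poor partner for copper. The electrophile is a 3-bromocoumarin, which under basic conditions is open to addition–elimination at C4 (cine substitution) and to ring contraction to a benzofuran-2-carboxylate. The identical halves must be differentiated by halogenation and a protecting group, again five operations after 3.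

**Alternative 3:** Cut the same C3–O7' bond by direct oxidative dehydrodimerisation of the carboxyl-free monomer A1, with C3–H as the leaving group. This is the shortest route on paper (four steps). However, for 2,6-dimethoxyphenols whose (vinylogous) para carbon bears hydrogen, radical coupling normally goes carbon to carbon (β–β coupling of sinapyl-type radicals, para–para coupling of 2,6-dimethoxyphenol). Here that leads to 7,7'-dihydroxy-6,6',8,8'-tetramethoxy-2H,2'H-[3,3'-bichromene]-2,2'-dione (3,3'-biisofraxidin) A5. Both coupling modes re-aromatise by the same proton loss, so the substrate offers no handle to discriminate. The chosen plan pays one step for a carboxyl group that blocks and charges the C–C site, makes the C–O path irreversible through CO2 loss, gives a milder ring synthesis (80 °C against about 200 °C), and keeps the products water-soluble during electrolysis.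

Key step: step 4

## Route

Step 1
Reactants: 1 4-hydroxy-3,5-dimethoxybenzaldehyde (syringaldehyde)
Product: 2 2-bromo-4-hydroxy-3,5-dimethoxybenzaldehyde
Conditions: Br2 (1.0 equiv), AcOH, 20 °C
Reagents that add atoms: bromine, BrBr
Why: Electrophilic aromatic bromination; C2 and C6 are the only free ring positions and are equivalent, each ortho to one OMe and para to the other, so a single monobromide can form, and the formyl group and the first bromine slow a second substitution.

Step 2
Reactants: 2 2-bromo-4-hydroxy-3,5-dimethoxybenzaldehyde
Product: 3 2,4-dihydroxy-3,5-dimethoxybenzaldehyde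
Conditions: NaOH (aq., excess), Cu powder (cat.), reflux, N2; then HCl
Reagents that add atoms: sodium hydroxide, [Na+].[OH-]
Why: Copper-mediated Ullmann-type hydroxylation of an aryl bromide activated by the ortho-formyl group, the reaction type that converts 5-bromovanillin into 5-hydroxyvanillin; the substrate reacts as its C4 phenolate, whose donation into the para-formyl group suppresses the Cannizzaro reaction.

Step 3
Reactants: 3 2,4-dihydroxy-3,5-dimethoxybenzaldehyde; 4 2,2-dimethyl-1,3-dioxane-4,6-dione (Meldrum's acid)
Product: 6 7-hydroxy-6,8-dimethoxy-2-oxo-2H-chromene-3-carboxylic acid, via arylidene Meldrum's acid 5 (not isolated)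
Conditions: piperidinium acetate (cat.), EtOH, 20 → 78 °C
Reagents that add atoms: Meldrum's acid (compound 4), CC1(C)OC(=O)CC(=O)O1
Why: Knoevenagel condensation of a salicylaldehyde with Meldrum's acid followed by acyl transfer to the 2-OH with loss of acetone, the standard entry to coumarin-3-carboxylic acids; only the 2-OH can reach the dioxanedione carbonyl, so the 4-OH ends as the free C7 phenol.

Step 4
Reactants: 6 7-hydroxy-6,8-dimethoxy-2-oxo-2H-chromene-3-carboxylic acid (two molecules)
Product: 8 7-[(7-hydroxy-6,8-dimethoxy-2-oxo-2H-chromen-3-yl)oxy]-6,8-dimethoxy-2-oxo-2H-chromene-3-carboxylic acid, via quinone methide ether 7 (not isolated)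
Conditions: constant-current electrolysis (graphite-felt anode, Pt cathode, undivided cell, about 2 mA cm−2, 0.5 F mol−1), NaHCO3 (2.5 equiv), H2O/MeCN 2:1, 20 °C, N2; then HCl to pH 2; unreacted 6 recycled
Reagents that add atoms: none
Why: Proposed new method: at pH 8 compound 6 is a phenolate–carboxylate dianion that gives up one electron at low anode potential to form a phenoxyl radical whose spin sits on O7 and, through C4a–C4=C3, on C3, while C6 and C8 are blocked by OMe and C4a is the ring fusion. Head-to-tail coupling of two such radicals (O7' of one to C3 of the other) gives the quinone methide ether 7, in which C3 is sp3 and bears the carboxylate; 7 cannot re-aromatise by proton loss and instead expels CO2 in a vinylogous β-keto-acid (Grob-type) fragmentation with the C7 carbonyl as electron sink, which makes the C–O coupling irreversible and gives 8. The closest known reaction types are the oxidative C–O coupling of 4-hydroxy-3,5-dimethoxybenzoic acid to a phenylene oxide with loss of CO2 at the carboxyl-bearing para carbon, and the 8–O–4 dehydrodimerisation of 4-hydroxycinnamates; new is the vinylogous case in which the carboxyl-bearing carbon is C3 of a coumarin. No ring is closed, and the only new stereocentre, C3 of 7, is transient and planar again in 8. The step needs C3–O7' coupling to win over C3–C3' coupling, and the carboxyl group should secure this: tail-to-tail coupling would join two fully substituted carbons that each bear a carboxylate anion (steric and Coulomb penalty, weak and reversible bond), whereas 2,6-dimethoxyphenols with hydrogen at the coupling carbon prefer C–C coupling. O–O coupling is reversible, and coupling at C4a, C6 or C8 offers no way to re-aromatise. The step also needs dimer over oligomer, because the ring-A phenol of 8 can couple again through oxygen; charge control (0.5 F mol−1), a high concentration of 6 and recycling of unreacted 6 should hold this back, and the ring-B carboxylate keeps 8 in solution and off the anode.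

Step 5
Reactants: 8 7-[(7-hydroxy-6,8-dimethoxy-2-oxo-2H-chromen-3-yl)oxy]-6,8-dimethoxy-2-oxo-2H-chromene-3-carboxylic acid
Product: 9 7-hydroxy-6,8-dimethoxy-3-[(6,8-dimethoxy-2-oxo-2H-chromen-7-yl)oxy]-2H-chromen-2-one (target, CNP0278842.0)
Conditions: Ag2CO3 (10 mol %), AcOH (cat.), DMSO, 120 °C, N2
Reagents that add atoms: none
Why: Silver(I)-catalysed protodecarboxylation of a coumarin-3-carboxylic acid (carboxylate → C3'–silver species with loss of CO2 → protonolysis); the near-neutral, non-nucleophilic medium should leave both lactones, the aryl vinyl ether and the methyl ethers untouched.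

## Compound list

1 | 4-hydroxy-3,5-dimethoxybenzaldehyde (syringaldehyde) | COc1cc(C=O)cc(OC)c1O | starting material
2 | 2-bromo-4-hydroxy-3,5-dimethoxybenzaldehyde | COc1cc(C=O)c(Br)c(OC)c1O | intermediate
3 | 2,4-dihydroxy-3,5-dimethoxybenzaldehyde | COc1cc(C=O)c(O)c(OC)c1O | intermediate
4 | 2,2-dimethyl-1,3-dioxane-4,6-dione (Meldrum's acid) | CC1(C)OC(=O)CC(=O)O1 | starting material
5 | 5-(2,4-dihydroxy-3,5-dimethoxybenzylidene)-2,2-dimethyl-1,3-dioxane-4,6-dione | COc1cc(C=C2C(=O)OC(C)(C)OC2=O)c(O)c(OC)c1O | intermediate (not isolated)
6 | 7-hydroxy-6,8-dimethoxy-2-oxo-2H-chromene-3-carboxylic acid | COc1cc2cc(C(=O)O)c(=O)oc2c(OC)c1O | intermediate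
7 | 3-[(3-carboxy-6,8-dimethoxy-2-oxo-2H-chromen-7-yl)oxy]-6,8-dimethoxy-2,7-dioxo-3,7-dihydro-2H-chromene-3-carboxylic acid (quinone methide ether, racemic at the transient C3) | O=C1C(OC)=CC2=CC(C(=O)O)(Oc3c(OC)cc4cc(C(=O)O)c(=O)oc4c3OC)C(=O)OC2=C1OC | intermediate (not isolated)
8 | 7-[(7-hydroxy-6,8-dimethoxy-2-oxo-2H-chromen-3-yl)oxy]-6,8-dimethoxy-2-oxo-2H-chromene-3-carboxylic acid | COc1cc2cc(Oc3c(OC)cc4cc(C(=O)O)c(=O)oc4c3OC)c(=O)oc2c(OC)c1O | intermediate
9 | 7-hydroxy-6,8-dimethoxy-3-[(6,8-dimethoxy-2-oxo-2H-chromen-7-yl)oxy]-2H-chromen-2-one | COc1cc2cc(Oc3c(OC)cc4ccc(=O)oc4c3OC)c(=O)oc2c(OC)c1O | target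

## Step count and risk

Total step count: 5. Longest linear sequence: 5 steps (1 → 2 → 3 → 6 → 8 → 9; step 4 joins two molecules of 6). No protecting group is used.

**Step 4 (key step, bears the label).** Four things are most likely to go wrong:
- Tail-to-tail C3–C3' coupling followed by loss of two CO2, if the steric and Coulomb argument is weaker than assumed.
- Chain growth: the ring-A phenol of 8 is re-oxidised to a radical that can only couple through oxygen and therefore picks up further radicals of 6 to give trimers and higher ethers.
- Slow coupling at the fully substituted C3, so that the radicals decay instead by over-oxidation (capture of water at C3, oxidative demethylation to quinones).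
- Filming of the anode.

On step-growth statistics the dimer should be the main coupled product only while less than about half of 6 is consumed, hence the charge limit. Fallback (known chemistry): it sets out from 6, uses aldehyde 3, and rejoins the route at the target 9, so step 5 is not needed. Acid 6 is protodecarboxylated under the conditions of step 5 to 7-hydroxy-6,8-dimethoxy-2H-chromen-2-one (isofraxidin) F1. O-Alkylation of F1 with tert-butyl bromoacetate (K2CO3, acetone, 56 °C) gives tert-butyl 2-[(6,8-dimethoxy-2-oxo-2H-chromen-7-yl)oxy]acetate F2. TFA in CH2Cl2 frees 2-[(6,8-dimethoxy-2-oxo-2H-chromen-7-yl)oxy]acetic acid F3. Perkin-type condensation of F3 with 3 in Ac2O/Et3N at 110 °C closes ring A and gives 3-[(6,8-dimethoxy-2-oxo-2H-chromen-7-yl)oxy]-6,8-dimethoxy-2-oxo-2H-chromen-7-yl acetate F4. HCl in MeOH at 40 °C removes the acetate to give 9.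

**Step 1.** Most likely failures are ipso attack of bromine at C1 (para to the free phenol) with loss of the formyl group, oxidation of the electron-rich phenol, and a second bromination at C6. Fallback: it sets out from 1 and rejoins at 2, with the phenol masked so that the ring can no longer react as a phenol at C1. Acetylation (Ac2O, pyridine) gives 4-formyl-2,6-dimethoxyphenyl acetate F5. Bromination (NBS, DMF) gives 3-bromo-4-formyl-2,6-dimethoxyphenyl acetate F6. Methanolysis (K2CO3, MeOH, 20 °C) gives 2.

**Step 2.** Most likely failures are reductive loss of bromine, incomplete substitution at the C–Br bond flanked by CHO and OMe, and air oxidation or Cannizzaro disproportionation in hot alkali. Fallback: it sets out from 2 and rejoins at 3, making the C–O bond through a C–B bond. Miyaura borylation (B2pin2, PdCl2(dppf), KOAc, dioxane, 90 °C) gives 4-hydroxy-3,5-dimethoxy-2-(4,4,5,5-tetramethyl-1,3,2-dioxaborolan-2-yl)benzaldehyde F7. Oxidation of the C–B bond with N-methylmorpholine N-oxide (THF, 20 °C), an oxidant that does not start a Dakin reaction of the hydroxy-aldehyde, gives 3 after aqueous work-up.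

**Step 5.** Most likely failures are oxidation of the free ring-A phenol by silver(I), with loss of the catalyst as metal, and slow CO2 extrusion from the electron-rich ring B. Fallback: it sets out from 8 and rejoins at 9 by an addition–decarboxylation–elimination sequence. Aqueous NaHSO3 at 100 °C adds to C4' of the doubly activated ring-B alkene, and the resulting malonic half-acid loses CO2 to give sodium 7-[(7-hydroxy-6,8-dimethoxy-2-oxo-2H-chromen-3-yl)oxy]-6,8-dimethoxy-2-oxo-3,4-dihydro-2H-chromene-4-sulfonate F8. Warm dilute HCl reverses the bisulfite addition and restores the C3'=C4' bond with the lactone closed, giving 9.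

## Further compounds

F1 | step 4 | 7-hydroxy-6,8-dimethoxy-2H-chromen-2-one (isofraxidin; same compound as A1) | COc1cc2ccc(=O)oc2c(OC)c1O
F2 | step 4 | tert-butyl 2-[(6,8-dimethoxy-2-oxo-2H-chromen-7-yl)oxy]acetate | COc1cc2ccc(=O)oc2c(OC)c1OCC(=O)OC(C)(C)C
F3 | step 4 | 2-[(6,8-dimethoxy-2-oxo-2H-chromen-7-yl)oxy]acetic acid (same compound as A2) | COc1cc2ccc(=O)oc2c(OC)c1OCC(=O)O
F4 | step 4 | 3-[(6,8-dimethoxy-2-oxo-2H-chromen-7-yl)oxy]-6,8-dimethoxy-2-oxo-2H-chromen-7-yl acetate | CC(=O)Oc1c(OC)cc2cc(Oc3c(OC)cc4ccc(=O)oc4c3OC)c(=O)oc2c1OC
F5 | step 1 | 4-formyl-2,6-dimethoxyphenyl acetate | COc1cc(C=O)cc(OC)c1OC(C)=O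
F6 | step 1 | 3-bromo-4-formyl-2,6-dimethoxyphenyl acetate | COc1cc(C=O)c(Br)c(OC)c1OC(C)=O
F7 | step 2 | 4-hydroxy-3,5-dimethoxy-2-(4,4,5,5-tetramethyl-1,3,2-dioxaborolan-2-yl)benzaldehyde | COc1cc(C=O)c(B2OC(C)(C)C(C)(C)O2)c(OC)c1O
F8 | step 5 | sodium 7-[(7-hydroxy-6,8-dimethoxy-2-oxo-2H-chromen-3-yl)oxy]-6,8-dimethoxy-2-oxo-3,4-dihydro-2H-chromene-4-sulfonate | [Na+].[O-]S(=O)(=O)C1CC(=O)Oc2c1cc(OC)c(Oc1cc3cc(OC)c(O)c(OC)c3oc1=O)c2OC
A1 | alternative 1 | 7-hydroxy-6,8-dimethoxy-2H-chromen-2-one (isofraxidin) | COc1cc2ccc(=O)oc2c(OC)c1O
A2 | alternative 1 | 2-[(6,8-dimethoxy-2-oxo-2H-chromen-7-yl)oxy]acetic acid | COc1cc2ccc(=O)oc2c(OC)c1OCC(=O)O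
A3 | alternative 2 | 3-bromo-6,8-dimethoxy-7-(methoxymethoxy)-2H-chromen-2-one | COCOc1c(OC)cc2cc(Br)c(=O)oc2c1OC
A4 | alternative 2 | 3-[(6,8-dimethoxy-2-oxo-2H-chromen-7-yl)oxy]-6,8-dimethoxy-7-(methoxymethoxy)-2H-chromen-2-one | COCOc1c(OC)cc2cc(Oc3c(OC)cc4ccc(=O)oc4c3OC)c(=O)oc2c1OC
A5 | alternative 3 | 7,7'-dihydroxy-6,6',8,8'-tetramethoxy-2H,2'H-[3,3'-bichromene]-2,2'-dione (3,3'-biisofraxidin) | COc1cc2cc(-c3cc4cc(OC)c(O)c(OC)c4oc3=O)c(=O)oc2c(OC)c1O
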